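Set summer beside its neighbour winter: the same L and the same time, but 3.33 times the D, and the question is what the extra D buys along the row.

all flasks: L 0.40 M; time 80 min
- winter: D 0.06 mol%
- summer: D 0.2 mol%
- midnight: D 0.6 mol%
- noon: D 2 mol%
- autumn: D 5 mol%

- amount of G at the end, in percent of the L charged for winter, summer, midnight, noon, autumn, in this order
- how the row runs (rises all the way / hardly changes / falls, then rises / falls all the way / rises, then falls)

- for a step with 2 of a species take k times the square, and two of it per event
- "hardly changes" means that all values lie within two and a half points (for a concentration: within two and a half percent of the largest)
- run time (winter): 80 min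

    L + D ⇌ L.D (K1 = 12.0 /M, k1 = 21.4 /M/min)
    2 D → D2 (k2 = 2.11 /M/min)
    L.D → D + G (k3 = 9.15 /min)

L binds D reversibly as L.D, L.D gives G and frees D, and two free D join as D2, outside the working round.

At the board I take the catalyst as standing. L.D lasts 0.0915 min, far shorter than the run, so it sits at steady state. Winter's 0.439 is its reach: the forward constant of L.D times loading times time, the charges of L turned over if every D sat as L.D throughout. Real occupation is lower: with m, the Michaelis constant over L's charge, at 1.28, my reckoning reads reach = m·ln(charge/left) + share converted. So winter reaches 19.3%, with the logarithm cut to its first term, which runs a little high. Midnight, with reach 4.39, reaches 93.0%. Noon, with 14.6, leaves 0.00230% of L. Loss of D is my correction: winter's half-life of D at its charge is 987 min, longer than the run.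

My colleague answers with the life view. Autumn's half-life at its charge is 11.8 min, shorter than the run, and a flask works only while its D lives. Reach within one life is 5.42, the loading cancelling, against autumn's nominal 36.6, so by this view noon and autumn should stall near 96.9%.

We agree on one thing. With L's charge held, L's fall and D's fall, each per charge, both run on loading times time, so equal reach should mean equal state.

The forecast stands on my side, with 18%, 50%, 89%, 99.6%, 99.9% and rises all the way, holding that “the catalyst dies only slowly”, though its midnight lies below mine.

The flask gives 18.0%, 50.2%, 88.8%, 99.6%, 100%: rises all the way, with midnight 4.2 percentage points under my figure.

Noon's 99.6% stands above the stall of 96.9%. The life view holds for the catalyst, though: autumn at 80.0 min has 86.4% of its catalyst as D2, with L at 0.0120%. Now the reach. Winter left for 800 min has reach 4.39, equal to midnight's, and holds L 11.2% against midnight's 11.2%. Summer left as long has reach 14.6, equal to noon's, and holds L 0.350% against noon's 0.353%.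

The numbers belong to no real substance.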